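**Plan**
- Cuts: first the nineteen O-benzyl bonds and the C8–Br bond of unit T, then the two C3–O gallate esters. Then, in unit T and after it in unit M (the two epicatechin gallates), the ring C bonds C3–C4 and C4–C4a. This leaves bromobenzofuranone 7 (used twice), (+)-catechin (unit B) and protected gallic acid.
- Enabling feature: taking C4 out of ring C of T or M leaves a 2-arylbenzofuran-3-one. C4, already bonded to C8 of the unit below, is a single carbon that fits between the ketone carbon C3 and the ring A carbon C4a.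
- Forward: ring C of B comes with catechin. Its C8 is turned into a diazomethyl group whose carbon is inserted into 7, enlarging the furanone to ring C of M. The bromine carried by 7 then becomes the next diazomethyl group, and a second insertion builds ring C of T.
- Stereochemistry: B from (+)-catechin. C2 of M and T by dynamic kinetic resolution of the labile furanone on a chiral scandium catalyst. C4 trans to the C2 aryl group (peri strain). C3 by hydride delivery anti to the C4 aryl group, then Mitsunobu inversion with the gallic acid.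

Key step: step 11

Remarks on the chemistry:
- Furanone 7 is formed as a racemate whose C2 centre equilibrates through the enol; the SMILES shows the (2R) form that is meant to react.
- The tris(oxazoline) antipode matched with the catechin-derived diazo compound has to be found by trial; (S,S,S) is written.
- C4 configurations are given as α/β (flavan convention, 2-aryl = α), because CIP descriptors at C4 change with remote substituents.
- Acid 21 and 2-(trifluoromethyl)benzenesulfonohydrazide are purchased.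

Step 1
Reactants: 1 phloroglucinol; 2 3,4-dihydroxyphenylacetic acid
Product: 3 2-(3,4-dihydroxyphenyl)-1-(2,4,6-trihydroxyphenyl)ethanone
Conditions: BF3·OEt2 (neat), 85 °C; aq. NaOAc
Reagents that add atoms: none
Why: BF3-promoted Friedel–Crafts (Houben–Hoesch-type) C-acylation of the symmetrical, highly nucleophilic phloroglucinol by an arylacetic acid is the standard deoxybenzoin synthesis and creates no stereocentre.

Step 2
Reactants: 3 2-(3,4-dihydroxyphenyl)-1-(2,4,6-trihydroxyphenyl)ethanone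
Product: 4 1-[2,4-bis(benzyloxy)-6-hydroxyphenyl]-2-[3,4-bis(benzyloxy)phenyl]ethanone
Conditions: BnBr (4.1 equiv), K2CO3, DMF, 0 °C to rt
Reagents that add atoms: benzyl bromide, BrCc1ccccc1
Why: Williamson etherification should take the four more acidic phenols, while the last ortho-OH, hydrogen-bonded to the ketone, stays free as is usual for 2-hydroxy-4,6-dialkoxyaryl ketones.

Step 3
Reactants: 4 1-[2,4-bis(benzyloxy)-6-hydroxyphenyl]-2-[3,4-bis(benzyloxy)phenyl]ethanone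
Product: 5 1-[4,6-bis(benzyloxy)-3-bromo-2-hydroxyphenyl]-2-[3,4-bis(benzyloxy)phenyl]ethanone
Conditions: NBS (1.0 equiv), CH2Cl2, −20 to 0 °C
Reagents that add atoms: N-bromosuccinimide, O=C1CCC(=O)N1Br
Why: Electrophilic aromatic bromination of chelated 2-hydroxy-4,6-dialkoxyaryl ketones goes to the position between the free OH and the neighbouring ether, which becomes C7 of the furanone and later C8 of the flavan.

Step 4
Reactants: 5 1-[4,6-bis(benzyloxy)-3-bromo-2-hydroxyphenyl]-2-[3,4-bis(benzyloxy)phenyl]ethanone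
Product: 7 rac-4,6-bis(benzyloxy)-2-[3,4-bis(benzyloxy)phenyl]-7-bromobenzofuran-3(2H)-one, via alpha-bromoketone 6 (not isolated)
Conditions: CuBr2 (2.1 equiv), EtOAc/CHCl3, reflux; filter; NaOAc, EtOH, rt, argon
Reagents that add atoms: none
Why: CuBr2 alpha-bromination of the enolisable aryl benzyl ketone, then intramolecular Williamson closure (5-exo-tet) of the ortho phenoxide onto the benzylic bromide, gives the coumaranone with C2 racemic and labile.

Step 5
Reactants: 8 (+)-catechin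
Product: 9 5,7,3',4'-tetra-O-benzyl-(+)-catechin
Conditions: BnBr (4.4 equiv), K2CO3, DMF, rt
Reagents that add atoms: benzyl bromide, BrCc1ccccc1
Why: Williamson etherification under carbonate conditions benzylates the four phenols and leaves the secondary alcohol and both stereocentres untouched.

Step 6
Reactants: 9 5,7,3',4'-tetra-O-benzyl-(+)-catechin
Product: 10 3,5,7,3',4'-penta-O-benzyl-(+)-catechin
Conditions: NaH, BnBr, DMF, 0 °C to rt
Reagents that add atoms: benzyl bromide, BrCc1ccccc1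
Why: Williamson etherification of the sodium alkoxide caps the 3-OH, which would otherwise interfere with the organolithium and diazo chemistry.

Step 7
Reactants: 10 3,5,7,3',4'-penta-O-benzyl-(+)-catechin
Product: 11 8-bromo-3,5,7,3',4'-penta-O-benzylcatechin
Conditions: NBS (1.0 equiv), CH2Cl2, −78 to 0 °C
Reagents that add atoms: N-bromosuccinimide, O=C1CCC(=O)N1Br
Why: Electrophilic bromination of benzylated, 3-O-protected flavan-3-ols with NBS is selective for C8 over C6.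

Step 8
Reactants: 11 8-bromo-3,5,7,3',4'-penta-O-benzylcatechin
Product: 13 8-formyl-3,5,7,3',4'-penta-O-benzylcatechin, via 8-lithio arene 12 (not isolated)
Conditions: n-BuLi (1.1 equiv), THF, −78 °C; DMF; aq. NH4Cl
Reagents that add atoms: N,N-dimethylformamide, CN(C)C=O
Why: Bromine–lithium exchange at C8 of benzylated flavans is fast at −78 °C, and trapping with DMF (Bouveault formylation) fixes the future interflavan carbon at C8.

Step 9
Reactants: 13 8-formyl-3,5,7,3',4'-penta-O-benzylcatechin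
Product: 14 (E)-N-[2-(trifluoromethyl)benzenesulfonyl]hydrazone of 13
Conditions: 2-(CF3)C6H4SO2NHNH2, MeOH/THF, rt
Reagents that add atoms: 2-(trifluoromethyl)benzenesulfonohydrazide, NNS(=O)(=O)c1ccccc1C(F)(F)F
Why: Condensation of an aryl aldehyde with a sulfonyl hydrazide gives the crystalline sulfonylhydrazone, a storable diazo precursor.

Step 10
Reactants: 14 (E)-N-[2-(trifluoromethyl)benzenesulfonyl]hydrazone of 13
Product: 16 8-(diazomethyl)-3,5,7,3',4'-penta-O-benzylcatechin, via hydrazone sodium salt 15 (not isolated)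
Conditions: NaH, CH2Cl2, −40 to −10 °C; cold filtration under argon; solution used at once
Reagents that add atoms: none
Why: Bamford–Stevens-type loss of sulfinate from the hydrazone anion is possible below 0 °C with the ortho-CF3 sulfonyl group, so the electron-rich aryldiazomethane should survive long enough to be used.

Step 11
Reactants: 7 rac-4,6-bis(benzyloxy)-2-[3,4-bis(benzyloxy)phenyl]-7-bromobenzofuran-3(2H)-one (1.5 equiv); 16 8-(diazomethyl)-3,5,7,3',4'-penta-O-benzylcatechin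
Product: 17 8-bromo-5,7,3',4'-tetra-O-benzyl-(2R)-flavan-3-one-(4β→8)-3,5,7,3',4'-penta-O-benzylcatechin (2,4-trans)
Conditions: Sc(OTf)3 (10 mol %), (S,S,S)-iPr-trisox [1,1,1-tris((4S)-4-isopropyl-4,5-dihydrooxazol-2-yl)ethane] (12 mol %), 4 Å MS, toluene/CH2Cl2, −78 to −45 °C, slow addition of 16; cold silica plug, concentration below 0 °C
Reagents that add atoms: none
Why: Proposed new method: the diazo carbon of 16 should add to the scandium-bound C3 carbonyl of (2R)-7 on the face opposite the C2 aryl group, and in the resulting diazonium alkoxide the electron-rich ring A carbon C3a (ortho and para oxygens) should migrate anti to the departing N2 in preference to the oxygenated sp3 carbon C2, so that C3–C4 and C4–C4a of unit M form in one operation. The closest known reactions are the Sc(OTf)3-catalysed ring expansion of cycloalkanones with aryldiazomethanes and the aryl-migrating diazo homologation of isatins to 3-hydroxyquinolin-2-ones. No ring is closed by cyclisation: the six-membered ring C arises by enlargement of the five-membered furanone through the 1,2-shift of C3a (which becomes C4a) onto the inserted carbon. C2 of 7 racemises through its enol faster than it is consumed, so the chiral scandium complex together with the fixed chirality of the catechin unit is expected to take only the (2R) form (dynamic kinetic resolution); C4, the most acidic position of the product, should settle trans to the C2 aryl group because the peri C5 benzyloxy group pushes the C4 aryl group pseudoaxial while the C2 aryl group stays equatorial. The step needs aryl over alkyl migration, carbonyl addition in preference to proton transfer from the acidic C2–H to the diazo carbon, and no second homologation; the trioxygenated ring A, Lewis-acid activation at low temperature in a non-polar medium, and the shielding of the product ketone by its two flanking aryl groups are relied on for these.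

Step 12
Reactants: 17 8-bromo-5,7,3',4'-tetra-O-benzyl-(2R)-flavan-3-one-(4β→8)-3,5,7,3',4'-penta-O-benzylcatechin
Product: 18 8-bromo-5,7,3',4'-tetra-O-benzylcatechin-(4β→8)-3,5,7,3',4'-penta-O-benzylcatechin (upper unit 2R,3S; 3β-OH cis to the 4β aryl group)
Conditions: NaBH4, CeCl3·7H2O, MeOH/THF, −78 °C, crude 17 used without delay
Reagents that add atoms: none
Why: Luche reduction at −78 °C should outrun enolisation and deliver hydride to the α face, anti to the pseudoaxial C4 aryl group, which sets C3 as the 3β-alcohol (2,3-trans-3,4-cis) and freezes C2 and C4.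

Step 13
Reactants: 18 8-bromo-5,7,3',4'-tetra-O-benzylcatechin-(4β→8)-3,5,7,3',4'-penta-O-benzylcatechin
Product: 20 8-formyl-5,7,3',4'-tetra-O-benzylcatechin-(4β→8)-3,5,7,3',4'-penta-O-benzylcatechin, via dilithio species 19 (not isolated)
Conditions: n-BuLi (2.2 equiv), THF, −78 °C; DMF; aq. NH4Cl
Reagents that add atoms: N,N-dimethylformamide, CN(C)C=O
Why: Deprotonation of the alcohol followed by bromine–lithium exchange and Bouveault formylation is done before the gallate ester is present, so no electrophile competes with DMF.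

Step 14
Reactants: 20 8-formyl-5,7,3',4'-tetra-O-benzylcatechin-(4β→8)-3,5,7,3',4'-penta-O-benzylcatechin; 21 3,4,5-tris(benzyloxy)benzoic acid
Product: 22 8-formyl-5,7,3',4'-tetra-O-benzyl-3-O-[3,4,5-tris(benzyloxy)benzoyl]epicatechin-(4β→8)-3,5,7,3',4'-penta-O-benzylcatechin
Conditions: PPh3, DIAD, toluene, 0 °C to rt (DIAD added last)
Reagents that add atoms: none
Why: Mitsunobu esterification should displace the equatorial 3β-oxyphosphonium group by the carboxylate along the unhindered axial path on the α face, inverting C3 to the 3α-gallate (2,3-cis-3,4-trans, upper unit 2R,3R).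

Step 15
Reactants: 22 8-formyl-5,7,3',4'-tetra-O-benzyl-3-O-[3,4,5-tris(benzyloxy)benzoyl]epicatechin-(4β→8)-3,5,7,3',4'-penta-O-benzylcatechin
Product: 23 (E)-N-[2-(trifluoromethyl)benzenesulfonyl]hydrazone of 22
Conditions: 2-(CF3)C6H4SO2NHNH2, MeOH/THF, rt
Reagents that add atoms: 2-(trifluoromethyl)benzenesulfonohydrazide, NNS(=O)(=O)c1ccccc1C(F)(F)F
Why: Sulfonylhydrazone condensation as in step 9; the hydrazide is not nucleophilic enough to touch the gallate ester.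

Step 16
Reactants: 23 (E)-N-[2-(trifluoromethyl)benzenesulfonyl]hydrazone of 22
Product: 25 8-(diazomethyl)-5,7,3',4'-tetra-O-benzyl-3-O-[3,4,5-tris(benzyloxy)benzoyl]epicatechin-(4β→8)-3,5,7,3',4'-penta-O-benzylcatechin, via hydrazone sodium salt 24 (not isolated)
Conditions: NaH, CH2Cl2, −40 to −10 °C; cold filtration under argon; solution used at once
Reagents that add atoms: none
Why: Bamford–Stevens-type sulfinate loss below 0 °C as in step 10; the non-nucleophilic base leaves the ester intact.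

Step 17
Reactants: 7 rac-4,6-bis(benzyloxy)-2-[3,4-bis(benzyloxy)phenyl]-7-bromobenzofuran-3(2H)-one (2 equiv); 25 8-(diazomethyl)-5,7,3',4'-tetra-O-benzyl-3-O-[3,4,5-tris(benzyloxy)benzoyl]epicatechin-(4β→8)-3,5,7,3',4'-penta-O-benzylcatechin
Product: 26 8-bromo-5,7,3',4'-tetra-O-benzyl-(2R)-flavan-3-one-(4β→8)-[5,7,3',4'-tetra-O-benzyl-3-O-(tri-O-benzylgalloyl)epicatechin]-(4β→8)-3,5,7,3',4'-penta-O-benzylcatechin (top unit 2,4-trans)
Conditions: Sc(OTf)3 (10 mol %), (S,S,S)-iPr-trisox (12 mol %), 4 Å MS, toluene/CH2Cl2, −78 to −45 °C, slow addition of 25; cold silica plug, concentration below 0 °C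
Reagents that add atoms: none
Why: Proposed new method: as in step 11, the diazo carbon at C8 of unit M should add to the scandium-activated ketone of (2R)-7 anti to its C2 aryl group, and ring A should migrate with loss of N2 to form C3–C4 and C4–C4a of unit T by ring enlargement, with C2 selected by dynamic kinetic resolution and C4 settling trans to the C2 aryl group; the closest known reactions are again the Sc(OTf)3-catalysed aryldiazomethane ring expansion of cycloalkanones and the aryl-migrating homologation of isatins.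

Step 18
Reactants: 26 8-bromo-5,7,3',4'-tetra-O-benzyl-(2R)-flavan-3-one-(4β→8)-[5,7,3',4'-tetra-O-benzyl-3-O-(tri-O-benzylgalloyl)epicatechin]-(4β→8)-3,5,7,3',4'-penta-O-benzylcatechin
Product: 27 8-bromo-5,7,3',4'-tetra-O-benzylcatechin-(4β→8)-[5,7,3',4'-tetra-O-benzyl-3-O-(tri-O-benzylgalloyl)epicatechin]-(4β→8)-3,5,7,3',4'-penta-O-benzylcatechin (top unit 2R,3S; 3β-OH cis to the 4β aryl group)
Conditions: NaBH4, CeCl3·7H2O, MeOH/THF, −78 °C, crude 26 used without delay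
Reagents that add atoms: none
Why: Luche reduction as in step 12 should deliver hydride anti to the pseudoaxial C4 aryl group of unit T; the benzoate-type ester is inert to borohydride at this temperature.

Step 19
Reactants: 27 8-bromo-5,7,3',4'-tetra-O-benzylcatechin-(4β→8)-[5,7,3',4'-tetra-O-benzyl-3-O-(tri-O-benzylgalloyl)epicatechin]-(4β→8)-3,5,7,3',4'-penta-O-benzylcatechin; 21 3,4,5-tris(benzyloxy)benzoic acid
Product: 28 8-bromo-5,7,3',4'-tetra-O-benzyl-3-O-(tri-O-benzylgalloyl)epicatechin-(4β→8)-[5,7,3',4'-tetra-O-benzyl-3-O-(tri-O-benzylgalloyl)epicatechin]-(4β→8)-3,5,7,3',4'-penta-O-benzylcatechin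
Conditions: PPh3, DIAD, toluene, 0 °C to rt
Reagents that add atoms: none
Why: Mitsunobu esterification as in step 14 should invert C3 of unit T to the 3α-gallate (2R,3R; 2,3-cis-3,4-trans).

Step 20
Reactants: 28 8-bromo-5,7,3',4'-tetra-O-benzyl-3-O-(tri-O-benzylgalloyl)epicatechin-(4β→8)-[5,7,3',4'-tetra-O-benzyl-3-O-(tri-O-benzylgalloyl)epicatechin]-(4β→8)-3,5,7,3',4'-penta-O-benzylcatechin
Product: 29 (−)-epicatechin 3-O-gallate-(4β→8)-(−)-epicatechin 3-O-gallate-(4β→8)-(+)-catechin (CNP0269915.2)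
Conditions: H2 (1 atm), Pd(OH)2/C, Et3N (1.2 equiv), THF/MeOH/H2O, rt; filtration; lyophilisation
Reagents that add atoms: none
Why: Catalytic hydrogenolysis should remove all nineteen benzyl ethers and the aryl bromide of unit T together, with Et3N buffering the HBr so that the acid-labile interflavan bonds and the gallate esters survive; no stereocentre is touched.

**Compound list**
1 | phloroglucinol | Oc1cc(O)cc(O)c1 | starting material
2 | 3,4-dihydroxyphenylacetic acid | OC(=O)Cc1ccc(O)c(O)c1 | starting material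
3 | 2-(3,4-dihydroxyphenyl)-1-(2,4,6-trihydroxyphenyl)ethanone | O=C(Cc1ccc(O)c(O)c1)c1c(O)cc(O)cc1O | intermediate
4 | 1-[2,4-bis(benzyloxy)-6-hydroxyphenyl]-2-[3,4-bis(benzyloxy)phenyl]ethanone | O=C(Cc1ccc(OCc9ccccc9)c(OCc9ccccc9)c1)c1c(O)cc(OCc9ccccc9)cc1OCc9ccccc9 | intermediate
5 | 1-[4,6-bis(benzyloxy)-3-bromo-2-hydroxyphenyl]-2-[3,4-bis(benzyloxy)phenyl]ethanone | O=C(Cc1ccc(OCc9ccccc9)c(OCc9ccccc9)c1)c1c(O)c(Br)c(OCc9ccccc9)cc1OCc9ccccc9 | intermediate
6 | rac-2-bromo-1-[4,6-bis(benzyloxy)-3-bromo-2-hydroxyphenyl]-2-[3,4-bis(benzyloxy)phenyl]ethanone (alpha-bromoketone, not isolated) | O=C(C(Br)c1ccc(OCc9ccccc9)c(OCc9ccccc9)c1)c1c(O)c(Br)c(OCc9ccccc9)cc1OCc9ccccc9 | intermediate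
7 | 4,6-bis(benzyloxy)-2-[3,4-bis(benzyloxy)phenyl]-7-bromobenzofuran-3(2H)-one, racemic and labile at C2, reacting (2R) form drawn | O=C1c2c(OCc9ccccc9)cc(OCc9ccccc9)c(Br)c2O[C@@H]1c1ccc(OCc9ccccc9)c(OCc9ccccc9)c1 | intermediate
8 | (+)-catechin, (2R,3S) | c1c(O)cc(O)c2c1O[C@H](c1ccc(O)c(O)c1)[C@@H](O)C2 | starting material
9 | 5,7,3',4'-tetra-O-benzyl-(+)-catechin | c1c(OCc9ccccc9)cc(OCc9ccccc9)c2c1O[C@H](c1ccc(OCc9ccccc9)c(OCc9ccccc9)c1)[C@@H](O)C2 | intermediate
10 | 3,5,7,3',4'-penta-O-benzyl-(+)-catechin | c1c(OCc9ccccc9)cc(OCc9ccccc9)c2c1O[C@H](c1ccc(OCc9ccccc9)c(OCc9ccccc9)c1)[C@@H](OCc9ccccc9)C2 | intermediate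
11 | 8-bromo-3,5,7,3',4'-penta-O-benzylcatechin | Brc1c(OCc9ccccc9)cc(OCc9ccccc9)c2c1O[C@H](c1ccc(OCc9ccccc9)c(OCc9ccccc9)c1)[C@@H](OCc9ccccc9)C2 | intermediate
12 | 8-lithio-3,5,7,3',4'-penta-O-benzylcatechin (not isolated) | [Li]c1c(OCc9ccccc9)cc(OCc9ccccc9)c2c1O[C@H](c1ccc(OCc9ccccc9)c(OCc9ccccc9)c1)[C@@H](OCc9ccccc9)C2 | intermediate
13 | 8-formyl-3,5,7,3',4'-penta-O-benzylcatechin | O=Cc1c(OCc9ccccc9)cc(OCc9ccccc9)c2c1O[C@H](c1ccc(OCc9ccccc9)c(OCc9ccccc9)c1)[C@@H](OCc9ccccc9)C2 | intermediate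
14 | (E)-N-[2-(trifluoromethyl)benzenesulfonyl]hydrazone of 13 | FC(F)(F)c1ccccc1S(=O)(=O)N/N=C/c1c(OCc9ccccc9)cc(OCc9ccccc9)c2c1O[C@H](c1ccc(OCc9ccccc9)c(OCc9ccccc9)c1)[C@@H](OCc9ccccc9)C2 | intermediate
15 | sodium salt of hydrazone 14 (not isolated) | [Na+].FC(F)(F)c1ccccc1S(=O)(=O)[N-]/N=C/c1c(OCc9ccccc9)cc(OCc9ccccc9)c2c1O[C@H](c1ccc(OCc9ccccc9)c(OCc9ccccc9)c1)[C@@H](OCc9ccccc9)C2 | intermediate
16 | 8-(diazomethyl)-3,5,7,3',4'-penta-O-benzylcatechin | [N-]=[N+]=Cc1c(OCc9ccccc9)cc(OCc9ccccc9)c2c1O[C@H](c1ccc(OCc9ccccc9)c(OCc9ccccc9)c1)[C@@H](OCc9ccccc9)C2 | intermediate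
17 | 8-bromo-5,7,3',4'-tetra-O-benzyl-(2R)-flavan-3-one-(4β→8)-3,5,7,3',4'-penta-O-benzylcatechin, 2,4-trans | O=C1[C@@H](c2c(OCc9ccccc9)cc(OCc9ccccc9)c3c2O[C@H](c2ccc(OCc9ccccc9)c(OCc9ccccc9)c2)[C@@H](OCc9ccccc9)C3)c2c(OCc9ccccc9)cc(OCc9ccccc9)c(Br)c2O[C@@H]1c1ccc(OCc9ccccc9)c(OCc9ccccc9)c1 | intermediate
18 | 8-bromo-5,7,3',4'-tetra-O-benzylcatechin-(4β→8)-3,5,7,3',4'-penta-O-benzylcatechin; upper unit 2R,3S with 3β-OH cis to the 4β aryl group | O[C@H]1[C@@H](c2c(OCc9ccccc9)cc(OCc9ccccc9)c3c2O[C@H](c2ccc(OCc9ccccc9)c(OCc9ccccc9)c2)[C@@H](OCc9ccccc9)C3)c2c(OCc9ccccc9)cc(OCc9ccccc9)c(Br)c2O[C@@H]1c1ccc(OCc9ccccc9)c(OCc9ccccc9)c1 | intermediate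
19 | 3-O-lithio-8-lithio derivative of 18 (not isolated) | [Li]O[C@H]1[C@@H](c2c(OCc9ccccc9)cc(OCc9ccccc9)c3c2O[C@H](c2ccc(OCc9ccccc9)c(OCc9ccccc9)c2)[C@@H](OCc9ccccc9)C3)c2c(OCc9ccccc9)cc(OCc9ccccc9)c([Li])c2O[C@@H]1c1ccc(OCc9ccccc9)c(OCc9ccccc9)c1 | intermediate
20 | 8-formyl-5,7,3',4'-tetra-O-benzylcatechin-(4β→8)-3,5,7,3',4'-penta-O-benzylcatechin; upper unit 2R,3S | O[C@H]1[C@@H](c2c(OCc9ccccc9)cc(OCc9ccccc9)c3c2O[C@H](c2ccc(OCc9ccccc9)c(OCc9ccccc9)c2)[C@@H](OCc9ccccc9)C3)c2c(OCc9ccccc9)cc(OCc9ccccc9)c(C=O)c2O[C@@H]1c1ccc(OCc9ccccc9)c(OCc9ccccc9)c1 | intermediate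
21 | 3,4,5-tris(benzyloxy)benzoic acid | OC(=O)c1cc(OCc9ccccc9)c(OCc9ccccc9)c(OCc9ccccc9)c1 | starting material
22 | 8-formyl-5,7,3',4'-tetra-O-benzyl-3-O-[3,4,5-tris(benzyloxy)benzoyl]epicatechin-(4β→8)-3,5,7,3',4'-penta-O-benzylcatechin; upper unit 2R,3R | O=C(O[C@@H]1[C@@H](c2c(OCc9ccccc9)cc(OCc9ccccc9)c3c2O[C@H](c2ccc(OCc9ccccc9)c(OCc9ccccc9)c2)[C@@H](OCc9ccccc9)C3)c2c(OCc9ccccc9)cc(OCc9ccccc9)c(C=O)c2O[C@@H]1c1ccc(OCc9ccccc9)c(OCc9ccccc9)c1)c1cc(OCc9ccccc9)c(OCc9ccccc9)c(OCc9ccccc9)c1 | intermediate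
23 | (E)-N-[2-(trifluoromethyl)benzenesulfonyl]hydrazone of 22 | O=C(O[C@@H]1[C@@H](c2c(OCc9ccccc9)cc(OCc9ccccc9)c3c2O[C@H](c2ccc(OCc9ccccc9)c(OCc9ccccc9)c2)[C@@H](OCc9ccccc9)C3)c2c(OCc9ccccc9)cc(OCc9ccccc9)c(/C=N/NS(=O)(=O)c4ccccc4C(F)(F)F)c2O[C@@H]1c1ccc(OCc9ccccc9)c(OCc9ccccc9)c1)c1cc(OCc9ccccc9)c(OCc9ccccc9)c(OCc9ccccc9)c1 | intermediate
24 | sodium salt of hydrazone 23 (not isolated) | [Na+].O=C(O[C@@H]1[C@@H](c2c(OCc9ccccc9)cc(OCc9ccccc9)c3c2O[C@H](c2ccc(OCc9ccccc9)c(OCc9ccccc9)c2)[C@@H](OCc9ccccc9)C3)c2c(OCc9ccccc9)cc(OCc9ccccc9)c(/C=N/[N-]S(=O)(=O)c4ccccc4C(F)(F)F)c2O[C@@H]1c1ccc(OCc9ccccc9)c(OCc9ccccc9)c1)c1cc(OCc9ccccc9)c(OCc9ccccc9)c(OCc9ccccc9)c1 | intermediate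
25 | 8-(diazomethyl)-5,7,3',4'-tetra-O-benzyl-3-O-[3,4,5-tris(benzyloxy)benzoyl]epicatechin-(4β→8)-3,5,7,3',4'-penta-O-benzylcatechin | O=C(O[C@@H]1[C@@H](c2c(OCc9ccccc9)cc(OCc9ccccc9)c3c2O[C@H](c2ccc(OCc9ccccc9)c(OCc9ccccc9)c2)[C@@H](OCc9ccccc9)C3)c2c(OCc9ccccc9)cc(OCc9ccccc9)c(C=[N+]=[N-])c2O[C@@H]1c1ccc(OCc9ccccc9)c(OCc9ccccc9)c1)c1cc(OCc9ccccc9)c(OCc9ccccc9)c(OCc9ccccc9)c1 | intermediate
26 | trimer ketone: 8-bromo-5,7,3',4'-tetra-O-benzyl-(2R)-flavan-3-one (2,4-trans) joined 4β→8 to the middle unit of 22, which is joined 4β→8 to penta-O-benzylcatechin | O=C(O[C@@H]1[C@@H](c2c(OCc9ccccc9)cc(OCc9ccccc9)c3c2O[C@H](c2ccc(OCc9ccccc9)c(OCc9ccccc9)c2)[C@@H](OCc9ccccc9)C3)c2c(OCc9ccccc9)cc(OCc9ccccc9)c([C@H]3c4c(OCc9ccccc9)cc(OCc9ccccc9)c(Br)c4O[C@H](c4ccc(OCc9ccccc9)c(OCc9ccccc9)c4)C3=O)c2O[C@@H]1c1ccc(OCc9ccccc9)c(OCc9ccccc9)c1)c1cc(OCc9ccccc9)c(OCc9ccccc9)c(OCc9ccccc9)c1 | intermediate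
27 | trimer alcohol: top unit 8-bromo-tetra-O-benzylcatechin (2R,3S; 3β-OH cis to the 4β aryl group), middle unit protected epicatechin gallate, bottom unit penta-O-benzylcatechin | O=C(O[C@@H]1[C@@H](c2c(OCc9ccccc9)cc(OCc9ccccc9)c3c2O[C@H](c2ccc(OCc9ccccc9)c(OCc9ccccc9)c2)[C@@H](OCc9ccccc9)C3)c2c(OCc9ccccc9)cc(OCc9ccccc9)c([C@H]3c4c(OCc9ccccc9)cc(OCc9ccccc9)c(Br)c4O[C@H](c4ccc(OCc9ccccc9)c(OCc9ccccc9)c4)[C@H]3O)c2O[C@@H]1c1ccc(OCc9ccccc9)c(OCc9ccccc9)c1)c1cc(OCc9ccccc9)c(OCc9ccccc9)c(OCc9ccccc9)c1 | intermediate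
28 | fully protected trimer: 8-bromo-tetra-O-benzyl-3-O-(tri-O-benzylgalloyl)epicatechin-(4β→8)-tetra-O-benzyl-3-O-(tri-O-benzylgalloyl)epicatechin-(4β→8)-penta-O-benzylcatechin | O=C(O[C@@H]1[C@@H](c2c(OCc9ccccc9)cc(OCc9ccccc9)c3c2O[C@H](c2ccc(OCc9ccccc9)c(OCc9ccccc9)c2)[C@@H](OCc9ccccc9)C3)c2c(OCc9ccccc9)cc(OCc9ccccc9)c([C@H]3c4c(OCc9ccccc9)cc(OCc9ccccc9)c(Br)c4O[C@H](c4ccc(OCc9ccccc9)c(OCc9ccccc9)c4)[C@@H]3OC(=O)c3cc(OCc9ccccc9)c(OCc9ccccc9)c(OCc9ccccc9)c3)c2O[C@@H]1c1ccc(OCc9ccccc9)c(OCc9ccccc9)c1)c1cc(OCc9ccccc9)c(OCc9ccccc9)c(OCc9ccccc9)c1 | intermediate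
29 | (−)-epicatechin 3-O-gallate-(4β→8)-(−)-epicatechin 3-O-gallate-(4β→8)-(+)-catechin | O=C(O[C@@H]1[C@@H](c2c(O)cc(O)c3c2O[C@H](c2ccc(O)c(O)c2)[C@@H](O)C3)c2c(O)cc(O)c([C@H]3c4c(O)cc(O)cc4O[C@H](c4ccc(O)c(O)c4)[C@@H]3OC(=O)c3cc(O)c(O)c(O)c3)c2O[C@@H]1c1ccc(O)c(O)c1)c1cc(O)c(O)c(O)c1 | target

**Step count**
Total: 20 steps. Longest linear sequence: 16 steps (8 to 29 through steps 5–20).

**Steps most likely to fail**

Step 11. What may go wrong:
- proton transfer from the acidic C2–H of 7 to the diazo carbon, so that the enol is benzylated instead of the carbonyl being attacked;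
- migration of C2 instead of ring A;
- insufficient discrimination between the interconverting enantiomers of 7, or epimerisation of the product ketone before it is reduced.

Fallback: the interflavan bonds would be made in the opposite polarity by the established Lewis-acid coupling of a C4-oxygenated epicatechin with C8 of the unit below. It sets out from 9 and 10 and returns at 28.
- Dess–Martin oxidation of 9 gives 5,7,3',4'-tetra-O-benzyl-(2R)-flavan-3-one F1, and L-Selectride reduction gives 5,7,3',4'-tetra-O-benzylepicatechin F2.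
- DDQ with ethylene glycol gives 4β-(2-hydroxyethoxy)-5,7,3',4'-tetra-O-benzylepicatechin F3, and NBS converts part of it into its 8-bromide F4.
- TMSOTf-mediated coupling of F3 with an excess of 10 should give 5,7,3',4'-tetra-O-benzylepicatechin-(4β→8)-penta-O-benzylcatechin F5.
- A second TMSOTf coupling of F4 at C8 of the upper unit of F5 gives the trimeric diol F6.
- Twofold Steglich esterification of F6 with 21 (DCC, DMAP) gives 28.

Step 17. What may go wrong: addition of the bulky dimeric diazo compound to the ketone becomes so slow that azine formation, carbene dimerisation and protonation of the diazo carbon take over, or the catalyst is mismatched with the larger chiral partner.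

Fallback: chain extension by Lewis-acid coupling. It sets out from 18 and returns at 28.
- Bromine–lithium exchange on 18 (n-BuLi, 2.2 equiv) and a methanol quench give the debrominated dimer alcohol F7.
- Mitsunobu esterification with 21 as in step 14 gives the dimer gallate with free C8, F8.
- TMSOTf coupling of F8 with the capped electrophile F4 (made from 9 as described for step 11) gives the trimer with a free 3α-OH on unit T, F9.
- Steglich esterification of F9 with 21 gives 28.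

Step 14 (the same concern applies to step 19). What may go wrong: the activated equatorial C3–O bond ionises with participation of the antiperiplanar O1–C2 or C4–C4a bond, giving ring contraction or retention, or elimination replaces the SN2 displacement.

Fallback: C3 is set by reagent-controlled reduction and the ester is made with retention. It sets out from 17 and returns at 22.
- Corey–Bakshi–Shibata reduction of 17 (catecholborane, the Me-CBS oxazaborolidine enantiomer that delivers hydride syn to the C4 aryl group) would give the 3α-alcohol, 8-bromo-5,7,3',4'-tetra-O-benzylepicatechin-(4β→8)-penta-O-benzylcatechin F10.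
- n-BuLi/DMF as in step 13 gives the 8-formyl 3α-alcohol F11.
- Steglich esterification of F11 with 21 gives 22.

**Further compounds**
F1 | step 11 | 5,7,3',4'-tetra-O-benzyl-(2R)-flavan-3-one | c1c(OCc9ccccc9)cc(OCc9ccccc9)c2c1O[C@H](c1ccc(OCc9ccccc9)c(OCc9ccccc9)c1)C(=O)C2
F2 | step 11 | 5,7,3',4'-tetra-O-benzyl-(−)-epicatechin | c1c(OCc9ccccc9)cc(OCc9ccccc9)c2c1O[C@H](c1ccc(OCc9ccccc9)c(OCc9ccccc9)c1)[C@H](O)C2
F3 | step 11 | 4β-(2-hydroxyethoxy)-5,7,3',4'-tetra-O-benzylepicatechin | O[C@@H]1[C@@H](OCCO)c2c(OCc9ccccc9)cc(OCc9ccccc9)cc2O[C@@H]1c1ccc(OCc9ccccc9)c(OCc9ccccc9)c1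
F4 | step 11 | 8-bromo-4β-(2-hydroxyethoxy)-5,7,3',4'-tetra-O-benzylepicatechin | O[C@@H]1[C@@H](OCCO)c2c(OCc9ccccc9)cc(OCc9ccccc9)c(Br)c2O[C@@H]1c1ccc(OCc9ccccc9)c(OCc9ccccc9)c1
F5 | step 11 | 5,7,3',4'-tetra-O-benzylepicatechin-(4β→8)-3,5,7,3',4'-penta-O-benzylcatechin | O[C@@H]1[C@@H](c2c(OCc9ccccc9)cc(OCc9ccccc9)c3c2O[C@H](c2ccc(OCc9ccccc9)c(OCc9ccccc9)c2)[C@@H](OCc9ccccc9)C3)c2c(OCc9ccccc9)cc(OCc9ccccc9)cc2O[C@@H]1c1ccc(OCc9ccccc9)c(OCc9ccccc9)c1
F6 | step 11 | 8-bromo-tetra-O-benzylepicatechin-(4β→8)-tetra-O-benzylepicatechin-(4β→8)-penta-O-benzylcatechin (3-OH free on both upper units) | O[C@@H]1[C@@H](c2c(OCc9ccccc9)cc(OCc9ccccc9)c3c2O[C@H](c2ccc(OCc9ccccc9)c(OCc9ccccc9)c2)[C@@H](OCc9ccccc9)C3)c2c(OCc9ccccc9)cc(OCc9ccccc9)c([C@H]3c4c(OCc9ccccc9)cc(OCc9ccccc9)c(Br)c4O[C@H](c4ccc(OCc9ccccc9)c(OCc9ccccc9)c4)[C@@H]3O)c2O[C@@H]1c1ccc(OCc9ccccc9)c(OCc9ccccc9)c1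
F7 | step 17 | 5,7,3',4'-tetra-O-benzylcatechin-(4β→8)-3,5,7,3',4'-penta-O-benzylcatechin (debrominated 18) | O[C@H]1[C@@H](c2c(OCc9ccccc9)cc(OCc9ccccc9)c3c2O[C@H](c2ccc(OCc9ccccc9)c(OCc9ccccc9)c2)[C@@H](OCc9ccccc9)C3)c2c(OCc9ccccc9)cc(OCc9ccccc9)cc2O[C@@H]1c1ccc(OCc9ccccc9)c(OCc9ccccc9)c1
F8 | step 17 | 5,7,3',4'-tetra-O-benzyl-3-O-[3,4,5-tris(benzyloxy)benzoyl]epicatechin-(4β→8)-3,5,7,3',4'-penta-O-benzylcatechin | O=C(O[C@@H]1[C@@H](c2c(OCc9ccccc9)cc(OCc9ccccc9)c3c2O[C@H](c2ccc(OCc9ccccc9)c(OCc9ccccc9)c2)[C@@H](OCc9ccccc9)C3)c2c(OCc9ccccc9)cc(OCc9ccccc9)cc2O[C@@H]1c1ccc(OCc9ccccc9)c(OCc9ccccc9)c1)c1cc(OCc9ccccc9)c(OCc9ccccc9)c(OCc9ccccc9)c1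
F9 | step 17 | 8-bromo-tetra-O-benzylepicatechin-(4β→8)-[tetra-O-benzyl-3-O-(tri-O-benzylgalloyl)epicatechin]-(4β→8)-penta-O-benzylcatechin (3-OH free on the top unit) | O=C(O[C@@H]1[C@@H](c2c(OCc9ccccc9)cc(OCc9ccccc9)c3c2O[C@H](c2ccc(OCc9ccccc9)c(OCc9ccccc9)c2)[C@@H](OCc9ccccc9)C3)c2c(OCc9ccccc9)cc(OCc9ccccc9)c([C@H]3c4c(OCc9ccccc9)cc(OCc9ccccc9)c(Br)c4O[C@H](c4ccc(OCc9ccccc9)c(OCc9ccccc9)c4)[C@@H]3O)c2O[C@@H]1c1ccc(OCc9ccccc9)c(OCc9ccccc9)c1)c1cc(OCc9ccccc9)c(OCc9ccccc9)c(OCc9ccccc9)c1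
F10 | step 14 | 8-bromo-5,7,3',4'-tetra-O-benzylepicatechin-(4β→8)-3,5,7,3',4'-penta-O-benzylcatechin | O[C@@H]1[C@@H](c2c(OCc9ccccc9)cc(OCc9ccccc9)c3c2O[C@H](c2ccc(OCc9ccccc9)c(OCc9ccccc9)c2)[C@@H](OCc9ccccc9)C3)c2c(OCc9ccccc9)cc(OCc9ccccc9)c(Br)c2O[C@@H]1c1ccc(OCc9ccccc9)c(OCc9ccccc9)c1
F11 | step 14 | 8-formyl-5,7,3',4'-tetra-O-benzylepicatechin-(4β→8)-3,5,7,3',4'-penta-O-benzylcatechin | O[C@@H]1[C@@H](c2c(OCc9ccccc9)cc(OCc9ccccc9)c3c2O[C@H](c2ccc(OCc9ccccc9)c(OCc9ccccc9)c2)[C@@H](OCc9ccccc9)C3)c2c(OCc9ccccc9)cc(OCc9ccccc9)c(C=O)c2O[C@@H]1c1ccc(OCc9ccccc9)c(OCc9ccccc9)c1
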